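**Retrosynthetic overview**
- Target ⇐ oxidation of the C1 carbinol and C6‑selective senecioylation of an epoxy cis‑1,6‑diol; the angelate is put on C3′–OH just before.
- Side chain: the C2′–C3′ bond comes from an asymmetric Nozaki–Hiyama–Kishi coupling of a C5 alkenyl triflate with 4‑methylpent‑3‑enal.
- Oxirane (second ring formed): epoxidation of the C2=C3 alkene anti to the C1/C6 silyloxy groups, done while the side chain is still only an electron‑poor enol triflate.
- C5–C2′ bond: nickel‑catalysed reductive coupling of the dienediol bis‑silyl ether with acetaldehyde, anti to the two oxygens.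
- Carbocycle (first ring, never opened): toluene, dearomatised by enzymatic cis‑dihydroxylation, which fixes C6 in the correct absolute sense; every later ring stereocentre is relayed from this diol face.

Convention and assumption (one line): locants C1–C6 and C1′–C7′ are those of the target (C1 = ring C=O, C2 = C–CH3, C5 bears the side chain, C6 bears the senecioate, C2′ is bonded to C5, C3′ is the carbinol carbon); β = face of the C5 side chain and epoxide oxygen, α = face of the C1/C6 oxygens; TBS = tert‑butyldimethylsilyl; toluene dioxygenase is used as recombinant whole cells.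

**Step 1**
Reactants: 1 toluene
Product: 2 (1S,2R)-3-methylcyclohexa-3,5-diene-1,2-diol
Conditions: E. coli JM109(pDTG601) whole cells (toluene dioxygenase), toluene vapour feed, glucose, O2, phosphate buffer pH 7.2, 35 °C
Reagents that add atoms: dioxygen, O=O
Why: Toluene dioxygenase carries out the enzymatic arene cis‑dihydroxylation (dearomatisation) of the 2,3‑bond on one enantiotopic face only, so both carbinol centres arise as the (1S,2R) diol (>98% ee) and the distal carbinol already has the configuration of C6 of the target.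

**Step 2**
Reactants: 2 (1S,2R)-3-methylcyclohexa-3,5-diene-1,2-diol
Product: 3 (1S,2R)-1,2-bis(TBSO)-3-methylcyclohexa-3,5-diene
Conditions: TBSOTf (2.5 equiv), 2,6‑lutidine, CH2Cl2, −78 → 0 °C
Reagents that add atoms: tert‑butyldimethylsilyl trifluoromethanesulfonate, CC(C)(C)[Si](C)(C)OS(=O)(=O)C(F)(F)F
Why: Silyl ether formation with the reactive triflate at low temperature outruns acid‑induced rearomatisation, masks both hydroxyls without touching a stereocentre and makes the α‑face of the diene the hindered one.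

**Step 3**
Reactants: 3 (1S,2R)-1,2-bis(TBSO)-3-methylcyclohexa-3,5-diene; 4 acetaldehyde
Product: 6 1α,6α-bis(TBSO)-5β-(1-hydroxyethyl)-2-methylcyclohex-2-ene (both carbinol epimers), via diethylborinate 5 (not isolated)
Conditions: Ni(acac)2 (10 mol %), Et3B (3 equiv), 4 (3 equiv), THF, rt; aqueous work‑up
Reagents that add atoms: none
Why: Nickel‑catalysed reductive coupling of a 1,3‑diene with an aldehyde (Tamaru homoallylation): zerovalent nickel joins the unsubstituted, more nucleophilic diene terminus C5 to the aldehyde on the face away from the two silyloxy groups (sets C5 as 5β), and ethyl transfer from boron followed by β‑hydride elimination puts the hydrogen on C4 so that the C2=C3 alkene remains; the new carbinol centre is unimportant because it is oxidised next.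

**Step 4**
Reactants: 6 1α,6α-bis(TBSO)-5β-(1-hydroxyethyl)-2-methylcyclohex-2-ene
Product: 7 5β-acetyl-1α,6α-bis(TBSO)-2-methylcyclohex-2-ene
Conditions: Dess–Martin periodinane, pyridine, CH2Cl2, 0 °C → rt
Reagents that add atoms: none
Why: Dess–Martin oxidation of the secondary alcohol under pyridine buffering converges both carbinol epimers on one methyl ketone and leaves the C5 centre (equatorial, trans to the C6 silyloxy group) untouched.

**Step 5**
Reactants: 7 5β-acetyl-1α,6α-bis(TBSO)-2-methylcyclohex-2-ene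
Product: 9 1α,6α-bis(TBSO)-2-methyl-5β-[1-(trifluoromethylsulfonyloxy)ethenyl]cyclohex-2-ene, via potassium enolate 8 (not isolated)
Conditions: KN(SiMe3)2, THF, −78 °C; then PhNTf2, −78 → 0 °C
Reagents that add atoms: N‑phenylbis(trifluoromethanesulfonimide), O=S(=O)(N(c1ccccc1)S(=O)(=O)C(F)(F)F)C(F)(F)F
Why: Kinetic deprotonation of the methyl ketone with the bulky amide base occurs at the methyl group, and O‑triflation of this less substituted enolate (enol triflate formation) gives the 1,1‑disubstituted alkenyl triflate without affecting the C5 centre.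

**Step 6**
Reactants: 9 1α,6α-bis(TBSO)-2-methyl-5β-[1-(trifluoromethylsulfonyloxy)ethenyl]cyclohex-2-ene
Product: 10 1α,6α-bis(TBSO)-2β,3β-epoxy-2-methyl-5β-[1-(trifluoromethylsulfonyloxy)ethenyl]cyclohexane
Conditions: dimethyldioxirane (acetone solution), CH2Cl2, 0 °C
Reagents that add atoms: dimethyldioxirane, CC1(C)OO1
Why: Dimethyldioxirane epoxidises only the electron‑rich trisubstituted ring alkene (the enol triflate alkene is electron‑poor) and attacks anti to the pseudoaxial allylic C1 silyloxy group, that is from the β‑face, which sets C2 and C3 (substrate‑controlled epoxidation of a cyclic allylic silyl ether).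

**Step 7**
Reactants: 11 4-methylpent-3-en-1-ol
Product: 12 4-methylpent-3-enal
Conditions: Dess–Martin periodinane, pyridine, CH2Cl2, 0 °C; used at once
Reagents that add atoms: none
Why: Dess–Martin oxidation under buffered, non‑basic conditions gives the β,γ‑unsaturated aldehyde without isomerisation to the conjugated enal; no stereocentre is formed.

**Step 8**
Reactants: 10 1α,6α-bis(TBSO)-2β,3β-epoxy-2-methyl-5β-[1-(trifluoromethylsulfonyloxy)ethenyl]cyclohexane; 12 4-methylpent-3-enal
Product: 15 1α,6α-bis(TBSO)-2β,3β-epoxy-5β-[(3S)-3-hydroxy-6-methylhepta-1,5-dien-2-yl]-2-methylcyclohexane, via alkenylchromium dichloride 13 (not isolated), via chromium alkoxide 14 (not isolated)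
Conditions: CrCl2 (4 equiv), NiCl2 (2 mol %), Kishi oxazoline–sulfonamide ligand (4.4 equiv), Et3N, THF, rt; then H2O
Reagents that add atoms: none
Why: Nozaki–Hiyama–Kishi coupling: nickel inserts into the alkenyl C–O bond of the triflate and hands the alkenyl group to chromium, the trivalent alkenylchromium adds to the aldehyde while tolerating the epoxide and silyl ethers, and the chiral sulfonamide ligand on chromium (enantiomer chosen for Re‑face attack, to be confirmed on a model) sets the 3′S carbinol.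

**Step 9**
Reactants: 15 1α,6α-bis(TBSO)-2β,3β-epoxy-5β-[(3S)-3-hydroxy-6-methylhepta-1,5-dien-2-yl]-2-methylcyclohexane; 16 angelic acid
Product: 18 1α,6α-bis(TBSO)-2β,3β-epoxy-5β-[(3S)-3-(angeloyloxy)-6-methylhepta-1,5-dien-2-yl]-2-methylcyclohexane, via mixed anhydride 17 (not isolated)
Conditions: 16, 2,4,6‑trichlorobenzoyl chloride, Et3N, toluene, rt; then 15, 80 °C
Reagents that add atoms: none
Why: Yamaguchi‑type esterification through the preformed mixed anhydride, run without an acyl‑transfer catalyst, acylates the hindered allylic alcohol with retention at C3′ and keeps the Z geometry of the angelate.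

**Step 10**
Reactants: 18 1α,6α-bis(TBSO)-2β,3β-epoxy-5β-[(3S)-3-(angeloyloxy)-6-methylhepta-1,5-dien-2-yl]-2-methylcyclohexane
Product: 19 2β,3β-epoxy-5β-[(3S)-3-(angeloyloxy)-6-methylhepta-1,5-dien-2-yl]-2-methylcyclohexane-1α,6α-diol
Conditions: Bu4NF, AcOH (1:1), THF, 0 → 40 °C
Reagents that add atoms: none
Why: Fluoride‑mediated desilylation driven by the strong Si–F bond, buffered with acetic acid so that the epoxide does not undergo Payne rearrangement and the angelate neither migrates nor isomerises; no stereocentre is touched.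

**Step 11**
Reactants: 19 2β,3β-epoxy-5β-[(3S)-3-(angeloyloxy)-6-methylhepta-1,5-dien-2-yl]-2-methylcyclohexane-1α,6α-diol; 20 3-methylbut-2-enoyl chloride
Product: 21 2β,3β-epoxy-5β-[(3S)-3-(angeloyloxy)-6-methylhepta-1,5-dien-2-yl]-2-methyl-6α-(senecioyloxy)cyclohexan-1α-ol
Conditions: 20 (1.1 equiv), pyridine, CH2Cl2, −20 °C
Reagents that add atoms: none
Why: Regioselective acylation of a cis‑1,2‑diol: the equatorial C6 hydroxyl reacts while the pseudoaxial C1 hydroxyl, flanked by the fully substituted epoxide carbon C2 and its methyl group, is too hindered at low temperature, so the senecioate goes to C6 with retention.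

**Step 12**
Reactants: 21 2β,3β-epoxy-5β-[(3S)-3-(angeloyloxy)-6-methylhepta-1,5-dien-2-yl]-2-methyl-6α-(senecioyloxy)cyclohexan-1α-ol
Product: 22 CNP0333561.1, (2S,3S,5S,6S)-2,3-epoxy-5-[(3S)-3-(angeloyloxy)-6-methylhepta-1,5-dien-2-yl]-2-methyl-6-(senecioyloxy)cyclohexan-1-one
Conditions: Dess–Martin periodinane, pyridine, CH2Cl2, 0 °C → rt
Reagents that add atoms: none
Why: Dess–Martin oxidation of the remaining hindered C1 alcohol gives the α,β‑epoxy ketone without touching any stereocentre, the C6 ester staying trans (diequatorial) to the C5 side chain.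

**Compound list**
1 | toluene | Cc1ccccc1 | starting material
2 | (1S,2R)-3-methylcyclohexa-3,5-diene-1,2-diol (its C1 becomes C6 and its C2 becomes C1 of the target) | CC1=CC=C[C@H](O)[C@@H]1O | intermediate
3 | (1S,2R)-1,2-bis(TBSO)-3-methylcyclohexa-3,5-diene | CC1=CC=C[C@H](O[Si](C)(C)C(C)(C)C)[C@@H]1O[Si](C)(C)C(C)(C)C | intermediate
4 | acetaldehyde | CC=O | starting material
5 | O‑diethylboryl ether of 6 (not isolated) | CC1=CC[C@@H](C(C)OB(CC)CC)[C@H](O[Si](C)(C)C(C)(C)C)[C@@H]1O[Si](C)(C)C(C)(C)C | intermediate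
6 | 1α,6α-bis(TBSO)-5β-(1-hydroxyethyl)-2-methylcyclohex-2-ene (carbinol epimers) | CC1=CC[C@@H](C(C)O)[C@H](O[Si](C)(C)C(C)(C)C)[C@@H]1O[Si](C)(C)C(C)(C)C | intermediate
7 | 5β-acetyl-1α,6α-bis(TBSO)-2-methylcyclohex-2-ene | CC1=CC[C@@H](C(C)=O)[C@H](O[Si](C)(C)C(C)(C)C)[C@@H]1O[Si](C)(C)C(C)(C)C | intermediate
8 | potassium enolate of 7 on the methyl side (not isolated) | CC1=CC[C@@H](C(=C)[O-])[C@H](O[Si](C)(C)C(C)(C)C)[C@@H]1O[Si](C)(C)C(C)(C)C.[K+] | intermediate
9 | 1α,6α-bis(TBSO)-2-methyl-5β-[1-(trifluoromethylsulfonyloxy)ethenyl]cyclohex-2-ene | CC1=CC[C@@H](C(=C)OS(=O)(=O)C(F)(F)F)[C@H](O[Si](C)(C)C(C)(C)C)[C@@H]1O[Si](C)(C)C(C)(C)C | intermediate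
10 | 1α,6α-bis(TBSO)-2β,3β-epoxy-2-methyl-5β-[1-(trifluoromethylsulfonyloxy)ethenyl]cyclohexane | C=C(OS(=O)(=O)C(F)(F)F)[C@@H]1C[C@@H]2O[C@]2(C)[C@@H](O[Si](C)(C)C(C)(C)C)[C@H]1O[Si](C)(C)C(C)(C)C | intermediate
11 | 4-methylpent-3-en-1-ol | CC(C)=CCCO | starting material
12 | 4-methylpent-3-enal | CC(C)=CCC=O | intermediate
13 | alkenylchromium dichloride from 10 (ligand on chromium omitted; not isolated) | C=C([Cr](Cl)Cl)[C@@H]1C[C@@H]2O[C@]2(C)[C@@H](O[Si](C)(C)C(C)(C)C)[C@H]1O[Si](C)(C)C(C)(C)C | intermediate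
14 | chromium alkoxide of 15 (ligand omitted; not isolated) | C=C([C@H](CC=C(C)C)O[Cr](Cl)Cl)[C@@H]1C[C@@H]2O[C@]2(C)[C@@H](O[Si](C)(C)C(C)(C)C)[C@H]1O[Si](C)(C)C(C)(C)C | intermediate
15 | 1α,6α-bis(TBSO)-2β,3β-epoxy-5β-[(3S)-3-hydroxy-6-methylhepta-1,5-dien-2-yl]-2-methylcyclohexane | C=C([C@H](CC=C(C)C)O)[C@@H]1C[C@@H]2O[C@]2(C)[C@@H](O[Si](C)(C)C(C)(C)C)[C@H]1O[Si](C)(C)C(C)(C)C | intermediate
16 | angelic acid, (Z)-2-methylbut-2-enoic acid | C/C=C(/C)C(=O)O | starting material
17 | angelic 2,4,6-trichlorobenzoic mixed anhydride (not isolated) | C/C=C(/C)C(=O)OC(=O)c1c(Cl)cc(Cl)cc1Cl | intermediate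
18 | 1α,6α-bis(TBSO)-2β,3β-epoxy-5β-[(3S)-3-(angeloyloxy)-6-methylhepta-1,5-dien-2-yl]-2-methylcyclohexane | C=C([C@H](CC=C(C)C)OC(=O)/C(C)=C\C)[C@@H]1C[C@@H]2O[C@]2(C)[C@@H](O[Si](C)(C)C(C)(C)C)[C@H]1O[Si](C)(C)C(C)(C)C | intermediate
19 | 2β,3β-epoxy-5β-[(3S)-3-(angeloyloxy)-6-methylhepta-1,5-dien-2-yl]-2-methylcyclohexane-1α,6α-diol | C=C([C@H](CC=C(C)C)OC(=O)/C(C)=C\C)[C@@H]1C[C@@H]2O[C@]2(C)[C@@H](O)[C@H]1O | intermediate
20 | 3-methylbut-2-enoyl chloride (senecioyl chloride) | CC(C)=CC(=O)Cl | starting material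
21 | 2β,3β-epoxy-5β-[(3S)-3-(angeloyloxy)-6-methylhepta-1,5-dien-2-yl]-2-methyl-6α-(senecioyloxy)cyclohexan-1α-ol | C=C([C@H](CC=C(C)C)OC(=O)/C(C)=C\C)[C@@H]1C[C@@H]2O[C@]2(C)[C@@H](O)[C@H]1OC(=O)C=C(C)C | intermediate
22 | CNP0333561.1, (2S,3S,5S,6S)-2,3-epoxy-5-[(3S)-3-(angeloyloxy)-6-methylhepta-1,5-dien-2-yl]-2-methyl-6-(senecioyloxy)cyclohexan-1-one | C=C([C@H](CC=C(C)C)OC(=O)/C(C)=C\C)[C@@H]1C[C@@H]2O[C@]2(C)C(=O)[C@H]1OC(=O)C=C(C)C | target

**Step count**
Total: 12 steps. Longest linear sequence: 11 steps (toluene to target, steps 1–6 and 8–12; step 7 is the one‑step side branch).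

**Three steps most likely to fail, with fallbacks**

Step 3 (nickel coupling on a hindered, doubly allylic‑oxygenated cyclic diene). The diene may be too encumbered, or hydrogen may be delivered to C2 instead of C4. The fallback sets out from 3 and replaces the organometallic coupling by a radical‑chain hydroacylation: Se‑phenyl ethaneselenoate, Bu3SnH added by syringe pump, AIBN, benzene, 80 °C. The acetyl radical adds to the unsubstituted diene terminus C5 anti to the silyloxy groups, and the resulting allyl radical takes hydrogen from the stannane at the less hindered C4. This gives methyl ketone 7 directly, so the route is rejoined at 7 and steps 3 and 4 are skipped; no new compound is formed on the way (F0).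

Step 8 (ligand‑controlled C3′ configuration; the base‑sensitive β,γ‑unsaturated aldehyde). If the chiral chromium complex gives poor selectivity or the wrong epimer, the fallback sets out from 10 and 12 and separates bond formation from stereocontrol. A plain coupling (CrCl2, NiCl2 cat., DMF, no chiral ligand) gives the C3′‑epimeric mixture of allylic alcohols F1. Dess–Martin oxidation of F1 gives the cross‑conjugated enone 1α,6α-bis(TBSO)-2β,3β-epoxy-2-methyl-5β-(6-methyl-3-oxohepta-1,5-dien-2-yl)cyclohexane F2. Corey–Bakshi–Shibata reduction of F2 with the (R)-methyl oxazaborolidine and catecholborane at −40 °C (alkenyl as the large group) then gives the 3′S alcohol, and the route is rejoined at 15.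

Step 11 (discrimination of the two secondary hydroxyls; possible 6→1 acyl migration). If the diol is acylated unselectively, the fallback sets out from 18 and differentiates the oxygens by stepwise deprotection instead. Limited HF·pyridine in THF/pyridine at 0 °C removes the less hindered C6 silyl ether first and gives the C1‑silyl‑protected C6 alcohol F3. Acylation of F3 with 20 (pyridine, DMAP cat.) gives the C6 senecioate C1 silyl ether F4. HF·pyridine at rt (acidic, so no acyl migration) then frees the C1 hydroxyl, and the route is rejoined at 21.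

**Further compounds**
F0 | step 3 | none | none
F1 | step 8 | 1α,6α-bis(TBSO)-2β,3β-epoxy-5β-(3-hydroxy-6-methylhepta-1,5-dien-2-yl)-2-methylcyclohexane, mixture of C3′ epimers | C=C(C(CC=C(C)C)O)[C@@H]1C[C@@H]2O[C@]2(C)[C@@H](O[Si](C)(C)C(C)(C)C)[C@H]1O[Si](C)(C)C(C)(C)C
F2 | step 8 | 1α,6α-bis(TBSO)-2β,3β-epoxy-2-methyl-5β-(6-methyl-3-oxohepta-1,5-dien-2-yl)cyclohexane | C=C(C(=O)CC=C(C)C)[C@@H]1C[C@@H]2O[C@]2(C)[C@@H](O[Si](C)(C)C(C)(C)C)[C@H]1O[Si](C)(C)C(C)(C)C
F3 | step 11 | 1α-(TBSO)-2β,3β-epoxy-5β-[(3S)-3-(angeloyloxy)-6-methylhepta-1,5-dien-2-yl]-2-methylcyclohexan-6α-ol | C=C([C@H](CC=C(C)C)OC(=O)/C(C)=C\C)[C@@H]1C[C@@H]2O[C@]2(C)[C@@H](O[Si](C)(C)C(C)(C)C)[C@H]1O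
F4 | step 11 | 1α-(TBSO)-2β,3β-epoxy-5β-[(3S)-3-(angeloyloxy)-6-methylhepta-1,5-dien-2-yl]-2-methyl-6α-(senecioyloxy)cyclohexane | C=C([C@H](CC=C(C)C)OC(=O)/C(C)=C\C)[C@@H]1C[C@@H]2O[C@]2(C)[C@@H](O[Si](C)(C)C(C)(C)C)[C@H]1OC(=O)C=C(C)C
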